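At early times the oak run shows 2.2% of its solid substrate as product at 2.50 h, so I treat the flask as stages in series with a lag: solid substrate dissolves to starting material, this turns into reactive form, and reagent takes reactive form to product.

| flask | solid substrate | reagent | remark | time |
|---|---|---|---|---|
| oak | 0.050 M | 0.090 M | run made earlier |  |
| ash | 0.050 M | 0.030 M | run made earlier |  |
| green | 0.050 M | 0.0600 M |  | 15 h |
| amber | 0.10 M | 0.0600 M |  | 15 h |
| red | 0.20 M | 0.0600 M |  | 15 h |

| run | time / h | product / % |
|---|---|---|
| oak | 0.833 | 0 |
| oak | 2.00 | 2.1 |
| oak | 2.50 | 2.2 |
| oak | 4.00 | 8.5 |
| oak | 5.00 | 13.3 |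
| ash | 0.417 | 0.4 |
| ash | 0.667 | 0.1 |
| ash | 1.00 | 0.4 |
| ash | 2.00 | 0 |
| ash | 3.00 | 1.6 |
| ash | 5.00 | 5.4 |

(scatter of a reading: 1 percentage point)

* [product] at the end for green, amber, red, in this order
* the course of these numbers from the first flask to the last (rises, then falls / falls, then rises / hardly changes / rises all the way / falls all the way)

- as a solid, counted per litre of solution: solid substrate
- candidate steps: solid substrate <-> starting material; reagent + reactive form -> product; starting material <-> reactive form
- at the start none of the solid substrate is in solution
- "hardly changes" means that all values lie within two and a half points (for a concentration: within two and a half percent of the largest)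

From 4.00 h to 5.00 h, oak's gain in product, taken as a fraction of its reagent charge per hour, is 0.0267 h⁻¹. I call this fraction the reagent drain, a pseudo-first-order constant. Ash, from 3.00 h to 5.00 h, reads 0.0317 h⁻¹, close to oak's value within the scatter.

I assume that the drain belongs to the dissolved material and holds at any loading while solid remains, which these runs cannot test. Over 15 h, ignoring the lag, my reckoning then makes 0.0198 M of product in each flask. That is a share of the solid charge of 39.6% for green, 19.8% for amber and 9.89% for red. Green has the smallest charge, yet its share stays below the whole charge, so I expect a level row.

The forecast differs: 0.03 M, 0.036 M, 0.037 M, rises all the way, since green “probably runs out of solid”.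

The flasks give 0.0240 M, 0.0240 M, 0.0240 M: hardly changes.

    solid substrate ⇌ starting material, rate k1*(cs1 - [starting material]) while solid is left; crystals form when [starting material] > cs1 (solubility = 19.0 mM, k = 0.360 h⁻¹)
    reagent + reactive form → product (k = 9.30 L mol⁻¹ h⁻¹)
    starting material ⇌ reactive form (K = 0.680, k = 0.340 h⁻¹)

At 15.0 h green still holds 14.7% of its solid substrate, and its starting material, now 26.8% of the charge, is made 1.05 times as fast as it is used up, each step taken net. Green's reagent stands at 60.1%, an average drain over 15 h of 0.0340 h⁻¹, beside the reading of 0.0267 h⁻¹ from oak, and red's reagent, at 60.1%, gives an average drain of 0.0339 h⁻¹.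

The earlier runs and the new flask are calculated with made-up constants; scatter was added.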